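## Structural features

The target is a 2,3-dihydro-1,4-benzodioxine neolignan. Ring A is a benzene ring that carries the two dioxane oxygens on C8a (O1) and C4a (O4), a methoxy group on C5 and an (E)-prop-1-enyl group on C7. The dioxane ring carries a 4-hydroxy-3,5-dimethoxyphenyl group (ring B) on C2 and a methyl group on C3. C2 and C3 are the only stereocentres; they are adjacent, both R, and their substituents are trans. Ring A is unsymmetrical, so there is also a constitutional demand: C2 must sit on O1, which is meta to both the methoxy carbon and the propenyl carbon, and C3 on O4, which is flanked by the methoxy group and para to the propenyl group. The fragile parts are the free ring B phenol, the propenyl styrene and the benzylic C2–O1 ether. The phenol is para to that ether and can open it through a quinone methide under base, heat or oxidants; the styrene would not survive carbenes, strong acid or hydrogenation. The real difficulty is to set two contiguous oxygen-bearing stereocentres in the absolute sense while keeping the pairing O1/C2 and O4/C3. The plan exploits the fact that C2 is bonded only to O1, C3, ring B and hydrogen. Taking C2 out leaves O1–C3–O4, a 2-methyl-1,3-benzodioxole acetal of a ring A catechol, and returning it as an aryl carbene is a one-carbon ring expansion that makes O1–C2 and C2–C3 together.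

## Logic of the disconnections

16 from 15: the cut is the S–O bond of the sulfonate on the ring B oxygen. The phenol stays masked to the end because it would insert into the carbene and would then be exposed to hydride, oxidant and strong base as a para-hydroxybenzyl aryl ether. The gain is that every earlier step runs on a substrate that cannot ionise. The forward step must neither heat a phenoxide nor reduce the styrene, so reductive S–O cleavage at room temperature is preferred to hot alkali.

15 from 13 and 14: the cut is the C=C bond of the propenyl group. An alkene cannot be present when the carbene is generated, so it has to be made after the ring. Cutting at the double bond leaves an aryl aldehyde and a two-carbon sulfone. The forward step must be E-selective and must spare the aryl sulfonate.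

13 from 12 from 11: no skeletal bond is cut; the C7 carbon is taken back from aldehyde through alcohol to methyl ester. The ester is the form in which this carbon passes the key step, because it is inert to rhodium carbenes and, being para to O4, lowers the electron density of that oxygen. The forward steps need a hydride that leaves the sulfonate alone and an oxidant that stops at the aldehyde.

11 from 3 and 10: the cuts are O1–C2 and C2–C3, which remove C2 with ring B as a carbene. This is the cut that simplifies most: the six-membered ring and both stereocentres vanish and what remains is a racemic five-membered acetal and an achiral diazo compound. The forward step must deliver the carbene to the future O1 and not O4, must turn the ylide into product by a 1,2-shift and not by proton transfer, and must set both centres under catalyst control.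

10 from 9 from 8: the cut is the N–S bond of the sulfonyl hydrazone anion (forward: loss of sulfinate). The aryldiazomethane is thereby never isolated and is fed slowly, which keeps carbene dimerisation down. The forward step needs a base that leaves no protic by-product and a release temperature the chiral catalyst tolerates.

8 from 6 and 7, and 6 from 4 and 5: the cuts are the C=N bond of the hydrazone and the O–S bond of the ring B sulfonate. A sulfonate is preferred to an ether or silyl ether because it withdraws electrons, which tames the diazo compound and stabilises the benzylic negative charge of the ylide. Both forward steps are routine condensations.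

3 from 1 and 2: the cuts are the two acetal C–O bonds. The gain is a commercial catechol ester and a commercial acetal. The forward step needs only acid and removal of the alcohol set free; the dimethyl acetal is chosen so that this alcohol matches the methyl ester.

## Other disconnections considered

Alternative 1: The cut removes three ring A bonds at once, C4a–C8a, C5–C6 and C7–C8, so ring A and the dioxane ring both disappear and the stereocentres remain on an open O1–C2–C3–O4 chain.
- Forward key step: the bis-ynol ether {4-[(1R,2R)-2-[(chloroethynyl)oxy]-1-(ethynyloxy)propyl]-2,6-dimethoxyphenoxy}tri(propan-2-yl)silane A1 would be cyclotrimerised with (E)-pent-3-en-1-yne A2 by Cp*RuCl(cod) at room temperature. The product would be the 5-chloro-7-propenyl benzodioxane silyl ether A3.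
- In favour: C2 and C3 would be set on an acyclic precursor by established asymmetric oxidation chemistry before any ring exists. The pairing O1/C2 and O4/C3 is written into the tether. The (E)-propenyl group arrives intact with the alkyne. On these three structural points the alternative is the better plan.
- Against: A1 is a double ynol ether of a secondary and a secondary benzylic alcohol, a class that is laborious to make and that fragments to ketenes on mild warming. The orientation of A2 in the ruthenacycle, which decides between 7- and 6-propenyl, rests only on the H versus Cl difference of the two alkyne termini. The alkene of A2 can itself enter the metallacycle. A3 still carries chlorine where the target has methoxy, so a hindered aryl chloride methoxylation and a desilylation must follow.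
- Comparison: alkyne cyclotrimerisation is an established reaction class and in that respect safer than an untested asymmetric ylide shift, though not on bis-ynol ethers of this kind. On step economy the chosen plan should be clearly shorter, eight steps against an estimated twelve or more.

Alternative 2: The cut is O4–C3 together with a C–H bond of the C3 methyl group, which turns the methyl-bearing centre into a vinyl group on C2.
- Forward key step: the allylic aryl ether 4-bromo-2-{[(1S)-1-{3,5-dimethoxy-4-[tri(propan-2-yl)silyloxy]phenyl}prop-2-en-1-yl]oxy}-6-methoxyphenol A4 would be treated with Co(salen), an N-fluoro-2,4,6-trimethylpyridinium salt and PhSiH3. A hydrogen atom is transferred to the terminal alkene carbon, the C3 radical is oxidised through a tetravalent cobalt alkyl, and the C4a phenol closes the ring in a 6-exo fashion to the 7-bromo benzodioxane A5.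
- In favour: cobalt hydride hydroalkoxylation by phenols is a known reaction class and is mild. The O1/O4 pairing is fixed in A4, which is better than relying on discrimination between two acetal oxygens. The bromide allows the (E)-propenyl group to be introduced in one cross-coupling step, a shorter end-game than the ester-to-propenyl sequence of the chosen plan.
- Against: only C2 is under reagent control (it must be set earlier by an enantioselective allylic etherification of a mono-protected catechol). C3 depends on substrate control in a cation-like closure, and the trans outcome is plausible but not assured. The electron-deficient C3 sits next to the benzylic, oxygen-bearing C2–H, so a 1,2-hydride shift to an oxygen-stabilised benzylic cation and closure to a five-membered acetal is a serious competitor. A4 is also an aryl allyl ether that can ionise or rearrange.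
- Comparison: mechanistically the alternative stands on firmer precedent. Stereochemically it splits control between catalyst and substrate, where the chosen plan sets both centres in one event. The step count would be similar or slightly higher, about ten.

Alternative 3: The cut is the O1–C8a aryl ether bond, which leaves an open-chain alcohol with both stereocentres in place.
- Forward key step: (1R,2R)-2-{2-bromo-6-methoxy-4-[(E)-prop-1-en-1-yl]phenoxy}-1-{3,5-dimethoxy-4-[tri(propan-2-yl)silyloxy]phenyl}propan-1-ol A6 would be cyclised with Pd(OAc)2, a di-tert-butyl biarylphosphine and Cs2CO3 to the silyl ether of the target A7. Fluoride then gives the target.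
- In favour: this is the most conservative plan. Intramolecular aryl etherification of secondary alcohols is known, both stereocentres are made earlier by standard methods and the C2–O bond is not broken, so stereochemical certainty is better than in the chosen plan. The position of the bromide fixes the regiochemistry, and the final unmasking of a silyl ether is milder than removal of a sulfonate.
- Against: the difficulty moves into A6, whose O4–C3 bond must be formed with stereocontrol at a secondary carbon on a phenol flanked by methoxy and bromine. The alkoxide-bound divalent palladium aryl intermediate has a benzylic β-hydrogen and can eliminate to a ketone with loss of the bromide. The propenyl styrene can undergo Heck-type coupling or isomerise. The electron-rich, doubly ortho-substituted bromide is slow in oxidative addition.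
- Comparison: more reliable on mechanism and stereochemistry, equal on the number of rings formed in the key step, but longer (an estimated nine to eleven steps) and less convergent than the chosen plan.

Key step: step 4

Remarks on the chemistry and assumptions:
- All benzodioxanes are numbered O1, C2 (ring B), C3 (methyl), O4, C4a, C5 (OMe), C6, C7, C8, C8a, also where nomenclature rules would number the ring the other way round.
- The structures of 3, 10 and 11 were re-derived from the target (trans, 2R,3R, C2 on the oxygen meta to the ester) and are mutually consistent.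
- The sense of induction of step 4 cannot be derived from precedent; the enantiomer of Rh2(PTTL)4 that gives (2R,3R)-11 is used.
- Three design changes serve the key step without touching the disconnection:
  - The dimethyl acetal replaces the diethyl acetal, so the alcohol released cannot scramble the methyl ester.
  - The hydrazone is deprotonated with NaH in a non-ethereal solvent, because alkoxide bases leave an alcohol that inserts into the carbene and THF or dioxane are better ylide acceptors than a benzodioxole.
  - Ring B is unmasked reductively at room temperature, not by hot alkali.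
- Sulfone 14 is taken to be a purchasable reagent.

Step 1
Reactants: 1 methyl 3,4-dihydroxy-5-methoxybenzoate; 2 acetaldehyde dimethyl acetal
Product: 3 racemic methyl 7-methoxy-2-methyl-1,3-benzodioxole-5-carboxylate
Conditions: 2 (5 equiv), p-TsOH·H2O (5 mol%), toluene, 85 °C, MeOH distilled off
Reagents that add atoms: acetaldehyde dimethyl acetal (2), CC(OC)OC
Why: Acid-catalysed transacetalisation: the mixed aryl methyl acetal ionises to an aryloxy-stabilised oxocarbenium ion that the neighbouring phenol closes to the benzodioxole, and removal of methanol drives the exchange. The acetal carbon is formed racemic, which is acceptable because step 4 erases it.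

Step 2
Reactants: 4 syringaldehyde; 5 p-toluenesulfonyl chloride
Product: 6 4-formyl-2,6-dimethoxyphenyl 4-methylbenzenesulfonate
Conditions: TsCl (1.2 equiv), Et3N (1.5 equiv), DMAP (5 mol%), CH2Cl2, 0 °C to rt
Reagents that add atoms: p-toluenesulfonyl chloride (5), Cc1ccc(cc1)S(=O)(=O)Cl
Why: O-Sulfonylation of an acidic, hindered phenol under amine base with nucleophilic catalysis; the aldehyde is untouched. The tosylate withdraws electrons from ring B and survives base, hydride and oxidant.

Step 3
Reactants: 6 4-formyl-2,6-dimethoxyphenyl 4-methylbenzenesulfonate; 7 p-toluenesulfonyl hydrazide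
Product: 8 4-{(E)-[2-(4-methylbenzenesulfonyl)hydrazinylidene]methyl}-2,6-dimethoxyphenyl 4-methylbenzenesulfonate
Conditions: TsNHNH2 (1.05 equiv), MeOH, 50 °C, then 0 °C and filtration
Reagents that add atoms: p-toluenesulfonyl hydrazide (7), Cc1ccc(cc1)S(=O)(=O)NN
Why: Condensation of an aryl aldehyde with a sulfonyl hydrazide should give the crystalline (E)-N-tosylhydrazone, the bench-stable carrier of the diazo group for a Bamford–Stevens release.

Step 4
Reactants: 8 4-{(E)-[2-(4-methylbenzenesulfonyl)hydrazinylidene]methyl}-2,6-dimethoxyphenyl 4-methylbenzenesulfonate; 3 racemic methyl 7-methoxy-2-methyl-1,3-benzodioxole-5-carboxylate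
Product: 11 methyl (2R,3R)-2-{3,5-dimethoxy-4-[(4-methylbenzenesulfonyl)oxy]phenyl}-5-methoxy-3-methyl-2,3-dihydro-1,4-benzodioxine-7-carboxylate, via hydrazone sodium salt 9 (not isolated), via aryldiazomethane 10 (not isolated)
Conditions: NaH (1.05 equiv), PhCF3, rt; then 3 (2 equiv), Rh2(PTTL)4 (2 mol%, enantiomer appropriate to the required 2R,3R configuration), BnEt3NCl (10 mol%), 40 °C
Reagents that add atoms: none
Why: Proposed new method: warming salt 9 with the phase-transfer catalyst releases aryldiazomethane 10 slowly; dirhodium tetrakis(N-phthaloyl-tert-leucinate), Rh2(PTTL)4, converts it into an electrophilic rhodium carbene, which is captured by the acetal oxygen of 3 that becomes O1 to give an oxonium ylide. The closest known reaction type is the Rh2(OAc)4- or Cu(acac)2-catalysed one-carbon ring expansion of aliphatic 1,3-dioxolanes to 1,4-dioxanes by diazo compounds through an oxonium ylide and Stevens [1,2]-shift, which has no enantioselective version and has not been run on benzodioxoles. The ylide should break its O1–C3 bond heterolytically, because C3 leaves as an oxocarbenium ion stabilised by O4 while the benzylic carbon keeps the negative charge, stabilised by rhodium and by the sulfonyloxy-substituted ring B. The six-membered ring then closes by recombination of this tethered ion pair at carbon, a 6-endo-trig attack of benzylic C2 on the C3=O4 oxocarbenium, so that O1–C2 (made in the ylide) and C2–C3 are both in place and the five-membered acetal has become the dioxane. Because C3 is planar in the ion pair, the racemic acetal centre of 3 is erased and both enantiomers of 3 should converge on one product. C2 is set by the face of the rhodium-associated benzylic carbon that the chiral carboxylate wall leaves open, and C3 by the oxocarbenium face that places its methyl group anti to ring B in a chair-like closure, which is also the diequatorial trans arrangement. The step needs site selectivity for O1 over O4 (O4 is shielded by the C5 methoxy group and deactivated by conjugation with the para ester); it also needs ylide formation to outrun carbene dimerisation, arene cyclopropanation and hydride abstraction from the acetal C–H (slow release of 10, excess 3, an electron-poor non-ethereal solvent and the electron-withdrawing tosylate all help), and C–C recombination to outrun proton transfer to a vinyl ether. The sense of asymmetric induction is not predictable and the catalyst enantiomer would be chosen to deliver (2R,3R)-11.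

Step 5
Reactants: 11 methyl (2R,3R)-2-{3,5-dimethoxy-4-[(4-methylbenzenesulfonyl)oxy]phenyl}-5-methoxy-3-methyl-2,3-dihydro-1,4-benzodioxine-7-carboxylate
Product: 12 4-[(2R,3R)-7-(hydroxymethyl)-5-methoxy-3-methyl-2,3-dihydro-1,4-benzodioxin-2-yl]-2,6-dimethoxyphenyl 4-methylbenzenesulfonate
Conditions: i-Bu2AlH (DIBAL-H, 2.5 equiv), CH2Cl2, −78 to −40 °C; aq. potassium sodium tartrate
Reagents that add atoms: none
Why: Hydride reduction of an aryl methyl ester to the benzylic alcohol; aryl sulfonates and the benzodioxane are inert to this reagent at low temperature and no stereocentre is involved.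

Step 6
Reactants: 12 4-[(2R,3R)-7-(hydroxymethyl)-5-methoxy-3-methyl-2,3-dihydro-1,4-benzodioxin-2-yl]-2,6-dimethoxyphenyl 4-methylbenzenesulfonate
Product: 13 4-[(2R,3R)-7-formyl-5-methoxy-3-methyl-2,3-dihydro-1,4-benzodioxin-2-yl]-2,6-dimethoxyphenyl 4-methylbenzenesulfonate
Conditions: MnO2 (activated, 15 equiv), CH2Cl2, rt
Reagents that add atoms: none
Why: MnO2 oxidises electron-rich benzylic alcohols selectively and stops at the aldehyde; the neutral heterogeneous conditions leave the sulfonate and both stereocentres alone.

Step 7
Reactants: 13 4-[(2R,3R)-7-formyl-5-methoxy-3-methyl-2,3-dihydro-1,4-benzodioxin-2-yl]-2,6-dimethoxyphenyl 4-methylbenzenesulfonate; 14 5-(ethylsulfonyl)-1-phenyl-1H-tetrazole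
Product: 15 4-[(2R,3R)-5-methoxy-3-methyl-7-[(E)-prop-1-en-1-yl]-2,3-dihydro-1,4-benzodioxin-2-yl]-2,6-dimethoxyphenyl 4-methylbenzenesulfonate
Conditions: 14 (1.3 equiv), KN(SiMe3)2 (1.25 equiv), DME, −60 °C; then 13, −60 °C to rt
Reagents that add atoms: 5-(ethylsulfonyl)-1-phenyl-1H-tetrazole (14), CCS(=O)(=O)c1nnnn1-c1ccccc1
Why: Julia–Kocienski olefination: the metalated 1-phenyltetrazolyl sulfone adds to the non-enolisable aryl aldehyde, and Smiles rearrangement with loss of SO2 and the tetrazolone anion gives the alkene, which should be E-selective with this sulfone class in DME. The aryl tosylate has no ortho hydrogen and should tolerate the brief exposure to the sulfonyl carbanion at low temperature.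

Step 8
Reactants: 15 4-[(2R,3R)-5-methoxy-3-methyl-7-[(E)-prop-1-en-1-yl]-2,3-dihydro-1,4-benzodioxin-2-yl]-2,6-dimethoxyphenyl 4-methylbenzenesulfonate
Product: 16 4-[(2R,3R)-5-methoxy-3-methyl-7-[(E)-prop-1-en-1-yl]-2,3-dihydro-1,4-benzodioxin-2-yl]-2,6-dimethoxyphenol
Conditions: Mg turnings (10 equiv), MeOH–THF (3:1), rt; aq. NH4Cl
Reagents that add atoms: none
Why: Reductive S–O cleavage of an aryl tosylate by electron transfer from magnesium in methanol liberates the phenol at room temperature, which avoids heating a para-hydroxybenzyl aryl ether in alkali. The electron-rich β-methylstyrene should lie beyond the reducing power needed for the sulfonate, and C2 and C3 are not touched.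

## Compound list

1 | methyl 3,4-dihydroxy-5-methoxybenzoate | COC(=O)c1cc(O)c(O)c(OC)c1 | starting material
2 | acetaldehyde dimethyl acetal (1,1-dimethoxyethane) | CC(OC)OC | starting material
3 | methyl 7-methoxy-2-methyl-1,3-benzodioxole-5-carboxylate (racemic) | COC(=O)c1cc(OC)c2OC(C)Oc2c1 | intermediate
4 | syringaldehyde (4-hydroxy-3,5-dimethoxybenzaldehyde) | COc1cc(C=O)cc(OC)c1O | starting material
5 | p-toluenesulfonyl chloride | Cc1ccc(cc1)S(=O)(=O)Cl | starting material
6 | 4-formyl-2,6-dimethoxyphenyl 4-methylbenzenesulfonate | O=Cc1cc(OC)c(OS(=O)(=O)c2ccc(C)cc2)c(OC)c1 | intermediate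
7 | p-toluenesulfonyl hydrazide | Cc1ccc(cc1)S(=O)(=O)NN | starting material
8 | 4-{(E)-[2-(4-methylbenzenesulfonyl)hydrazinylidene]methyl}-2,6-dimethoxyphenyl 4-methylbenzenesulfonate | Cc1ccc(cc1)S(=O)(=O)N/N=C/c1cc(OC)c(OS(=O)(=O)c2ccc(C)cc2)c(OC)c1 | intermediate
9 | sodium salt of 8 (N-sodio tosylhydrazone, formed in the flask) | [Na+].Cc1ccc(cc1)S(=O)(=O)[N-]/N=C/c1cc(OC)c(OS(=O)(=O)c2ccc(C)cc2)c(OC)c1 | intermediate
10 | 4-(diazomethyl)-2,6-dimethoxyphenyl 4-methylbenzenesulfonate (formed in the flask) | [N-]=[N+]=Cc1cc(OC)c(OS(=O)(=O)c2ccc(C)cc2)c(OC)c1 | intermediate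
11 | methyl (2R,3R)-2-{3,5-dimethoxy-4-[(4-methylbenzenesulfonyl)oxy]phenyl}-5-methoxy-3-methyl-2,3-dihydro-1,4-benzodioxine-7-carboxylate | COC(=O)c1cc(OC)c2c(c1)O[C@H](c1cc(OC)c(OS(=O)(=O)c3ccc(C)cc3)c(OC)c1)[C@@H](C)O2 | intermediate
12 | 4-[(2R,3R)-7-(hydroxymethyl)-5-methoxy-3-methyl-2,3-dihydro-1,4-benzodioxin-2-yl]-2,6-dimethoxyphenyl 4-methylbenzenesulfonate | OCc1cc(OC)c2c(c1)O[C@H](c1cc(OC)c(OS(=O)(=O)c3ccc(C)cc3)c(OC)c1)[C@@H](C)O2 | intermediate
13 | 4-[(2R,3R)-7-formyl-5-methoxy-3-methyl-2,3-dihydro-1,4-benzodioxin-2-yl]-2,6-dimethoxyphenyl 4-methylbenzenesulfonate | O=Cc1cc(OC)c2c(c1)O[C@H](c1cc(OC)c(OS(=O)(=O)c3ccc(C)cc3)c(OC)c1)[C@@H](C)O2 | intermediate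
14 | 5-(ethylsulfonyl)-1-phenyl-1H-tetrazole | CCS(=O)(=O)c1nnnn1-c1ccccc1 | starting material
15 | 4-[(2R,3R)-5-methoxy-3-methyl-7-[(E)-prop-1-en-1-yl]-2,3-dihydro-1,4-benzodioxin-2-yl]-2,6-dimethoxyphenyl 4-methylbenzenesulfonate | C/C=C/c1cc(OC)c2c(c1)O[C@H](c1cc(OC)c(OS(=O)(=O)c3ccc(C)cc3)c(OC)c1)[C@@H](C)O2 | intermediate
16 | 4-[(2R,3R)-5-methoxy-3-methyl-7-[(E)-prop-1-en-1-yl]-2,3-dihydro-1,4-benzodioxin-2-yl]-2,6-dimethoxyphenol | C/C=C/c1cc(OC)c2c(c1)O[C@H](c1cc(OC)c(O)c(OC)c1)[C@@H](C)O2 | target

## Step count and least certain steps

Total: 8 steps. Longest linear sequence: 7 steps (steps 2 to 8, from 4); step 1 is a one-step branch that joins at step 4.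

**Step 4 (key step, new method).**
- What may go wrong:
  - Capture of the carbene by the weakly basic acetal oxygen may be too slow, so that carbene dimerisation, azine formation, attack of the sulfinate by-product or hydride abstraction from the acetal C–H takes over.
  - Ylide formation at O4 would give the constitutional isomer.
  - The ion pair may collapse by proton transfer and not by C–C bond formation.
  - The acetal carbon may retain stereochemical memory (recombination in the solvent cage with retention), which would cap both diastereo- and enantioselectivity.
  - The donor-only carbene may leave the metal before the shift, which would cost facial control.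
- Fallback, built only on known reactions, from 1 back to 11:
  - Ethyl (S)-lactate is converted with MeNHOMe·HCl and i-PrMgCl into (S)-2-hydroxy-N-methoxy-N-methylpropanamide F1.
  - A Mitsunobu reaction of F1 with 1 (PPh3, DIAD, THF) should occur at the more acidic phenol para to the ester and with inversion, to give methyl 3-hydroxy-5-methoxy-4-{[(2R)-1-[methoxy(methyl)amino]-1-oxopropan-2-yl]oxy}benzoate F2. The future C3 is then already R.
  - Separately, commercial 4-bromo-2,6-dimethoxyphenol is tosylated to 4-bromo-2,6-dimethoxyphenyl 4-methylbenzenesulfonate F3. Bromine–magnesium exchange with i-PrMgCl·LiCl gives {3,5-dimethoxy-4-[(4-methylbenzenesulfonyl)oxy]phenyl}magnesium chloride F4.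
  - Two equivalents of F4 (one is spent on the phenol) add to the N-methoxy-N-methylamide of F2 to give methyl 4-{[(2R)-1-{3,5-dimethoxy-4-[(4-methylbenzenesulfonyl)oxy]phenyl}-1-oxopropan-2-yl]oxy}-3-hydroxy-5-methoxybenzoate F5.
  - Chelation-controlled reduction with Zn(BH4)2 at −20 °C should favour the erythro alcohol methyl 4-{[(1S,2R)-1-{3,5-dimethoxy-4-[(4-methylbenzenesulfonyl)oxy]phenyl}-1-hydroxypropan-2-yl]oxy}-3-hydroxy-5-methoxybenzoate F6; the threo epimer is removed by chromatography.
  - An intramolecular Mitsunobu reaction of F6 (PPh3, DIAD) closes O1–C2 with inversion at the benzylic carbon and delivers 11.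
  - This costs six operations in place of one and carries its own risk of epimerisation next to the ketone of F5, but every reaction type in it is established.

**Step 8.**
- What may go wrong: electron transfer to the styrene with saturation of the propenyl double bond, or, if the medium turns strongly basic, phenoxide-triggered opening of the C2–O1 ether through a quinone methide with loss of the C2 configuration.
- Fallback, from 12 back to 16: the order is changed so that the sulfonate is cleaved before any alkene exists.
  - Mg in MeOH on 12 gives 4-[(2R,3R)-7-(hydroxymethyl)-5-methoxy-3-methyl-2,3-dihydro-1,4-benzodioxin-2-yl]-2,6-dimethoxyphenol F7.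
  - MnO2 oxidises its benzylic alcohol to (2R,3R)-2-(4-hydroxy-3,5-dimethoxyphenyl)-5-methoxy-3-methyl-2,3-dihydro-1,4-benzodioxine-7-carbaldehyde F8.
  - Julia–Kocienski olefination with 14, using one extra equivalent of KN(SiMe3)2 for the phenol and a cold quench, gives 16 directly.

**Step 7.**
- What may go wrong: insufficient E-selectivity with an electron-rich aryl aldehyde, or self-condensation of the metalated sulfone before it meets the aldehyde.
- Fallback, from 13 back to 15:
  - EtMgBr (THF, −78 °C) adds to 13 to give 4-[(2R,3R)-7-(1-hydroxypropyl)-5-methoxy-3-methyl-2,3-dihydro-1,4-benzodioxin-2-yl]-2,6-dimethoxyphenyl 4-methylbenzenesulfonate F9, as a mixture of epimers at the new carbinol carbon, which does not matter.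
  - Dilute acid-catalysed dehydration (p-TsOH, toluene, 70 °C) through the O4-stabilised benzylic cation should give the conjugated alkene 15 with the thermodynamically preferred E geometry.

**Step 1.**
- What may go wrong: incomplete exchange on the deactivated, hindered catechol, loss of the volatile acetal before it reacts, or acid-promoted oligomerisation through aryl vinyl ether intermediates.
- Fallback, from 1 back to 3:
  - Vinyl transfer from vinyl acetate with [Ir(cod)Cl]2 and Na2CO3 (toluene, 100 °C) gives methyl 3-(ethenyloxy)-4-hydroxy-5-methoxybenzoate F10. The regioisomeric vinyl ether would serve equally.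
  - A catalytic amount of camphorsulfonic acid in CH2Cl2 then adds the neighbouring phenol across the vinyl ether in the Markovnikov sense to close the acetal 3.

## Further compounds

F1 | step 4 | (S)-2-hydroxy-N-methoxy-N-methylpropanamide | C[C@H](O)C(=O)N(C)OC
F2 | step 4 | methyl 3-hydroxy-5-methoxy-4-{[(2R)-1-[methoxy(methyl)amino]-1-oxopropan-2-yl]oxy}benzoate | C[C@@H](Oc1c(O)cc(cc1OC)C(=O)OC)C(=O)N(C)OC
F3 | step 4 | 4-bromo-2,6-dimethoxyphenyl 4-methylbenzenesulfonate | Brc1cc(OC)c(OS(=O)(=O)c2ccc(C)cc2)c(OC)c1
F4 | step 4 | {3,5-dimethoxy-4-[(4-methylbenzenesulfonyl)oxy]phenyl}magnesium chloride | Cl[Mg]c1cc(OC)c(OS(=O)(=O)c2ccc(C)cc2)c(OC)c1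
F5 | step 4 | methyl 4-{[(2R)-1-{3,5-dimethoxy-4-[(4-methylbenzenesulfonyl)oxy]phenyl}-1-oxopropan-2-yl]oxy}-3-hydroxy-5-methoxybenzoate | C[C@@H](Oc1c(O)cc(cc1OC)C(=O)OC)C(=O)c1cc(OC)c(OS(=O)(=O)c2ccc(C)cc2)c(OC)c1
F6 | step 4 | methyl 4-{[(1S,2R)-1-{3,5-dimethoxy-4-[(4-methylbenzenesulfonyl)oxy]phenyl}-1-hydroxypropan-2-yl]oxy}-3-hydroxy-5-methoxybenzoate | C[C@@H](Oc1c(O)cc(cc1OC)C(=O)OC)[C@@H](O)c1cc(OC)c(OS(=O)(=O)c2ccc(C)cc2)c(OC)c1
F7 | step 8 | 4-[(2R,3R)-7-(hydroxymethyl)-5-methoxy-3-methyl-2,3-dihydro-1,4-benzodioxin-2-yl]-2,6-dimethoxyphenol | OCc1cc(OC)c2c(c1)O[C@H](c1cc(OC)c(O)c(OC)c1)[C@@H](C)O2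
F8 | step 8 | (2R,3R)-2-(4-hydroxy-3,5-dimethoxyphenyl)-5-methoxy-3-methyl-2,3-dihydro-1,4-benzodioxine-7-carbaldehyde | O=Cc1cc(OC)c2c(c1)O[C@H](c1cc(OC)c(O)c(OC)c1)[C@@H](C)O2
F9 | step 7 | 4-[(2R,3R)-7-(1-hydroxypropyl)-5-methoxy-3-methyl-2,3-dihydro-1,4-benzodioxin-2-yl]-2,6-dimethoxyphenyl 4-methylbenzenesulfonate (both carbinol epimers) | CCC(O)c1cc(OC)c2c(c1)O[C@H](c1cc(OC)c(OS(=O)(=O)c3ccc(C)cc3)c(OC)c1)[C@@H](C)O2
F10 | step 1 | methyl 3-(ethenyloxy)-4-hydroxy-5-methoxybenzoate | C=COc1cc(cc(OC)c1O)C(=O)OC
A1 | alternative 1 | {4-[(1R,2R)-2-[(chloroethynyl)oxy]-1-(ethynyloxy)propyl]-2,6-dimethoxyphenoxy}tri(propan-2-yl)silane | C#CO[C@H](c1cc(OC)c(O[Si](C(C)C)(C(C)C)C(C)C)c(OC)c1)[C@@H](C)OC#CCl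
A2 | alternative 1 | (E)-pent-3-en-1-yne | C/C=C/C#C
A3 | alternative 1 | {4-[(2R,3R)-5-chloro-3-methyl-7-[(E)-prop-1-en-1-yl]-2,3-dihydro-1,4-benzodioxin-2-yl]-2,6-dimethoxyphenoxy}tri(propan-2-yl)silane | C/C=C/c1cc(Cl)c2c(c1)O[C@H](c1cc(OC)c(O[Si](C(C)C)(C(C)C)C(C)C)c(OC)c1)[C@@H](C)O2
A4 | alternative 2 | 4-bromo-2-{[(1S)-1-{3,5-dimethoxy-4-[tri(propan-2-yl)silyloxy]phenyl}prop-2-en-1-yl]oxy}-6-methoxyphenol | Brc1cc(OC)c(O)c(c1)O[C@H](c1cc(OC)c(O[Si](C(C)C)(C(C)C)C(C)C)c(OC)c1)C=C
A5 | alternative 2 | {4-[(2R,3R)-7-bromo-5-methoxy-3-methyl-2,3-dihydro-1,4-benzodioxin-2-yl]-2,6-dimethoxyphenoxy}tri(propan-2-yl)silane | Brc1cc(OC)c2c(c1)O[C@H](c1cc(OC)c(O[Si](C(C)C)(C(C)C)C(C)C)c(OC)c1)[C@@H](C)O2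
A6 | alternative 3 | (1R,2R)-2-{2-bromo-6-methoxy-4-[(E)-prop-1-en-1-yl]phenoxy}-1-{3,5-dimethoxy-4-[tri(propan-2-yl)silyloxy]phenyl}propan-1-ol | C/C=C/c1cc(OC)c(O[C@H](C)[C@H](O)c2cc(OC)c(O[Si](C(C)C)(C(C)C)C(C)C)c(OC)c2)c(Br)c1
A7 | alternative 3 | {4-[(2R,3R)-5-methoxy-3-methyl-7-[(E)-prop-1-en-1-yl]-2,3-dihydro-1,4-benzodioxin-2-yl]-2,6-dimethoxyphenoxy}tri(propan-2-yl)silane | C/C=C/c1cc(OC)c2c(c1)O[C@H](c1cc(OC)c(O[Si](C(C)C)(C(C)C)C(C)C)c(OC)c1)[C@@H](C)O2
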